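**Plan**

1. Retrosynthesis: the ester C(=O)–O bond between the two C15 halves is cut first. The butenolide half is the dehydrated lactone of the other half, so both go back to one cyclohexanone β-keto ester (14) that already carries the (E)-2-(silyloxymethyl)acrylate side chain.
2. The cyclohexane of 14 is a hidden p-menthane: the ring CH bearing the side chain is β to the ring carboxyl carbon, and the ring CH bearing isopropyl is the inner carbon of a prenyl unit. The bond between these two CH carbons is therefore cut to an acyclic alkylidene β-keto ester whose 4-methylpent-3-enyl chain closes onto the alkylidene carbon (terpinyl-type conjugate ene cyclisation).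
3. The acyclic precursor is cut at its alkylidene C=C (Knoevenagel) into a prenylated acetoacetate and a C5 enal made by Morita–Baylis–Hillman chemistry.
4. Forward: enal 8 (steps 1–5) and keto ester 11 (step 6) are joined (7), the cyclohexanone ring is closed (8) and the isopropenyl group reduced (9). Compound 14 then gives the butenolide acid 18 (second ring, steps 10–12) and the diol 20 (steps 13–14), which are esterified and deprotected (15–17).
5. Stereochemistry: the two ring CH centres come from the catalyst-controlled chair closure in step 8, the carboxyl-bearing centre from equilibration to the all-equatorial keto ester, the tertiary carbinol from equatorial osmylation of an exocyclic methylene, and both acrylate geometries are the thermodynamic E ones.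

Key step: step 8

Assumption: the (S,S)-ligand is taken to give the (1S,2R,3S) enantiomer of 13 by analogy with its Mukaiyama–Michael reactions of chelating alkylidene 1,3-dicarbonyl compounds; if the sense proves opposite, the (R,R)-ligand is used with no other change.

**Route**

Step 1
Reactants: 1 tert-butyl acrylate; 2 2,2-dimethoxyacetaldehyde (60 % aqueous solution)
Product: 3 tert-butyl 3-hydroxy-4,4-dimethoxy-2-methylidenebutanoate (racemic)
Conditions: DABCO (1 equiv), 1,4-dioxane/H2O 1:1, rt
Reagents that add atoms: none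
Why: Morita–Baylis–Hillman reaction of an activated α,α-dialkoxy aldehyde, which aqueous dioxane should speed up for the slow tert-butyl acrylate; the new carbinol centre is racemic and is removed in step 2.

Step 2
Reactants: 3 tert-butyl 3-hydroxy-4,4-dimethoxy-2-methylidenebutanoate
Product: 5 tert-butyl (2E)-2-[(acetyloxy)methyl]-4,4-dimethoxybut-2-enoate, via secondary acetate 4 (not isolated)
Conditions: Ac2O, pyridine, DMAP (cat.), CH2Cl2, 0 °C to rt; evaporate; DABCO (0.2 equiv), THF, reflux
Reagents that add atoms: acetic anhydride, CC(=O)OC(C)=O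
Why: O-acetylation followed by DABCO-catalysed allylic transposition of the Morita–Baylis–Hillman acetate (amine addition–elimination, then acetate return at CH2) should move the ester to the primary terminus under thermodynamic control, placing the acetal carbon trans to the tert-butyl ester (E).

Step 3
Reactants: 5 tert-butyl (2E)-2-[(acetyloxy)methyl]-4,4-dimethoxybut-2-enoate
Product: 6 tert-butyl (2E)-2-(hydroxymethyl)-4,4-dimethoxybut-2-enoate
Conditions: K2CO3 (0.2 equiv), MeOH, 0 °C
Reagents that add atoms: none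
Why: base-catalysed transesterification should remove the unhindered primary acetate much faster than methoxide touches the tert-butyl ester or the acetal.

Step 4
Reactants: 6 tert-butyl (2E)-2-(hydroxymethyl)-4,4-dimethoxybut-2-enoate
Product: 7 tert-butyl (2E)-2-{[(tert-butyldiphenylsilyl)oxy]methyl}-4,4-dimethoxybut-2-enoate
Conditions: TBDPSCl, imidazole, CH2Cl2, rt
Reagents that add atoms: tert-butyl(chloro)diphenylsilane, CC(C)(C)[Si](Cl)(c1ccccc1)c1ccccc1
Why: standard silylation of a primary alcohol; the tert-butyldiphenylsilyl ether is chosen because it should survive the trifluoroacetic acid of step 12.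

Step 5
Reactants: 7 tert-butyl (2E)-2-{[(tert-butyldiphenylsilyl)oxy]methyl}-4,4-dimethoxybut-2-enoate
Product: 8 tert-butyl (2E)-2-{[(tert-butyldiphenylsilyl)oxy]methyl}-4-oxobut-2-enoate
Conditions: 5 % aqueous oxalic acid on SiO2, CH2Cl2, rt
Reagents that add atoms: water, O
Why: mild acid-catalysed acetal hydrolysis on wet silica should unmask the enal without cleaving the silyl ether or the tert-butyl ester; the E geometry is also the thermodynamic one.

Step 6
Reactants: 9 tert-butyl 3-oxobutanoate; 10 1-bromo-3-methylbut-2-ene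
Product: 11 tert-butyl 7-methyl-3-oxooct-6-enoate
Conditions: NaH, THF, 0 °C; n-BuLi, 0 °C; then 10, 0 °C to rt; aqueous NH4Cl
Reagents that add atoms: none
Why: γ-alkylation of the acetoacetate dianion, in which the more basic terminal carbanion should displace the allylic bromide (SN2) and leave the doubly activated CH2 free for step 7.

Step 7
Reactants: 11 tert-butyl 7-methyl-3-oxooct-6-enoate; 8 tert-butyl (2E)-2-{[(tert-butyldiphenylsilyl)oxy]methyl}-4-oxobut-2-enoate
Product: 12 di-tert-butyl (2E,4Z)-2-{[(tert-butyldiphenylsilyl)oxy]methyl}-5-(5-methylhex-4-enoyl)hexa-2,4-dienedioate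
Conditions: piperidine (0.1 equiv), AcOH (0.1 equiv), CH2Cl2, 4 Å molecular sieves, 0 °C
Reagents that add atoms: none
Why: Knoevenagel condensation of the β-keto ester with the enal; the preferred isomer should have the dienyl group cis to the twisted ester (4Z), and the minor isomer can be re-equilibrated under the same amine catalyst.

Step 8
Reactants: 12 di-tert-butyl (2E,4Z)-2-{[(tert-butyldiphenylsilyl)oxy]methyl}-5-(5-methylhex-4-enoyl)hexa-2,4-dienedioate
Product: 13 tert-butyl (1S,2R,3S)-2-[(1E)-3-tert-butoxy-2-{[(tert-butyldiphenylsilyl)oxy]methyl}-3-oxoprop-1-en-1-yl]-6-oxo-3-(prop-1-en-2-yl)cyclohexane-1-carboxylate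
Conditions: [Cu((S,S)-tBu-box)](SbF6)2 (10 mol %), made from CuCl2, AgSbF6 and (S,S)-tBu-box [2,2'-(propane-2,2-diyl)bis((4S)-4-tert-butyl-4,5-dihydro-1,3-oxazole)]; CH2Cl2, 4 Å molecular sieves, −40 to 0 °C
Reagents that add atoms: none
Why: Proposed new method: two-point binding of the ketone and ester carbonyls of 12 to the cationic divalent copper bis(oxazoline) complex lowers the LUMO of the alkylidene, the trisubstituted C=C of the 4-methylpent-3-enyl chain attacks the alkylidene carbon to give a tertiary carbocation and a copper enolate, and a methyl hydrogen passes to the enolate (stepwise conjugate ene reaction) to leave the isopropenyl group. The closest known reactions are the Lewis-acid-promoted intramolecular ene reaction of alkylidene 1,3-dicarbonyl compounds with trisubstituted alkenes and the copper bis(oxazoline)-catalysed Mukaiyama–Michael and carbonyl-ene reactions of chelating dicarbonyl acceptors, whereas an enantioselective version with a simple alkene as nucleophile and the tether running through the ketone is not established. The cyclohexanone closes in a 6-endo-trig mode at the acceptor (both alkylidene carbons become ring atoms) and exo with respect to the attacking alkene, through a chair-like transition state. The ring carbon carrying the side chain is set by the (4Z) geometry of 12 (dienyl trans to the ketone carbon, hence equatorial) and the isopropenyl-bearing carbon by the equatorial placement of the developing 2-propyl cation, which together should give the 2,3-trans relationship; the absolute sense comes from the tert-butyl groups of the ligand, which shield one face of the planar chelate, and the ester-bearing carbon settles trans (equatorial) by enolisation. The step needs attack at the alkylidene carbon and not at the two dienoate carbons, which ring size secures (six atoms against seven or eight), and it needs the catalysed path to outrun closure by adventitious achiral acid, which low temperature, sieves and a halide-free cationic complex should secure.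

Step 9
Reactants: 13 the isopropenyl cyclohexanone keto ester from step 8
Product: 14 tert-butyl (1S,2S,3R)-2-[(1E)-3-tert-butoxy-2-{[(tert-butyldiphenylsilyl)oxy]methyl}-3-oxoprop-1-en-1-yl]-6-oxo-3-(propan-2-yl)cyclohexane-1-carboxylate
Conditions: H2 (1 atm), RhCl(PPh3)3 (5 mol %), benzene, rt
Reagents that add atoms: none
Why: homogeneous hydrogenation with RhCl(PPh3)3 should reduce the unhindered 1,1-disubstituted alkene far faster than the trisubstituted, electron-poor acrylate; no stereocentre is formed.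

Step 10
Reactants: 14 the isopropyl cyclohexanone keto ester from step 9
Product: 15 tert-butyl (5R,6S)-6-[(1E)-3-tert-butoxy-2-{[(tert-butyldiphenylsilyl)oxy]methyl}-3-oxoprop-1-en-1-yl]-5-(propan-2-yl)-2-{[(trifluoromethyl)sulfonyl]oxy}cyclohex-1-ene-1-carboxylate
Conditions: NaH, THF, 0 °C; PhNTf2, 0 °C to rt
Reagents that add atoms: N-phenylbis(trifluoromethanesulfonimide), O=S(=O)(N(c1ccccc1)S(=O)(=O)C(F)(F)F)C(F)(F)F
Why: O-sulfonylation of the sodium enolate of the β-keto ester should give the tetrasubstituted enol triflate; the ester-bearing centre is flattened on purpose and the two remaining CH centres are not acidic.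

Step 11
Reactants: 15 the enol triflate from step 10
Product: 16 tert-butyl (5R,6S)-6-[(1E)-3-tert-butoxy-2-{[(tert-butyldiphenylsilyl)oxy]methyl}-3-oxoprop-1-en-1-yl]-2-(hydroxymethyl)-5-(propan-2-yl)cyclohex-1-ene-1-carboxylate
Conditions: Bu3SnCH2OH, Pd(PPh3)4 (5 mol %), LiCl (3 equiv), 1,4-dioxane, 90 °C
Reagents that add atoms: (tributylstannyl)methanol, OC[Sn](CCCC)(CCCC)CCCC
Why: Stille coupling of the electron-poor enol triflate with the hydroxymethylstannane on zerovalent palladium (chloride assists transmetalation) should place the future lactone CH2O carbon cis to the ring ester.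

Step 12
Reactants: 16 the allylic alcohol di-tert-butyl ester from step 11
Product: 18 (2E)-2-{[(tert-butyldiphenylsilyl)oxy]methyl}-3-[(4S,5R)-3-oxo-5-(propan-2-yl)-1,3,4,5,6,7-hexahydro-2-benzofuran-4-yl]prop-2-enoic acid, via hydroxy diacid 17 (not isolated)
Conditions: TFA/CH2Cl2 1:4, 0 °C to rt
Reagents that add atoms: none
Why: acidolysis of both tert-butyl esters (tert-butyl cation pathway) followed by spontaneous lactonisation of the cis γ-hydroxy acid should give the butenolide, while the primary tert-butyldiphenylsilyl ether should survive this acid.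

Step 13
Reactants: 14 the isopropyl cyclohexanone keto ester from step 9
Product: 19 tert-butyl (1S,2S,3R)-2-[(1E)-3-tert-butoxy-2-{[(tert-butyldiphenylsilyl)oxy]methyl}-3-oxoprop-1-en-1-yl]-6-methylidene-3-(propan-2-yl)cyclohexane-1-carboxylate
Conditions: Zn, CH2Br2, TiCl4 (reagent formed beforehand in THF), CH2Cl2, 0 °C to rt
Reagents that add atoms: dibromomethane, BrCBr
Why: Takai–Lombardo methylenation with the non-basic gem-dimetallic reagent should convert the ketone, and not the esters, into the exocyclic alkene without enolate chemistry, so the trans (equatorial) ester centre is kept.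

Step 14
Reactants: 19 the exocyclic methylene ester from step 13
Product: 20 tert-butyl (1S,2S,3R,6S)-2-[(1E)-3-tert-butoxy-2-{[(tert-butyldiphenylsilyl)oxy]methyl}-3-oxoprop-1-en-1-yl]-6-hydroxy-6-(hydroxymethyl)-3-(propan-2-yl)cyclohexane-1-carboxylate
Conditions: OsO4 (2 mol %), NMO (1.5 equiv), acetone/H2O 5:1, 0 °C to rt
Reagents that add atoms: N-methylmorpholine N-oxide, C[N+]1([O-])CCOCC1; water, O
Why: catalytic osmium tetroxide dihydroxylation should pick the electron-rich 1,1-disubstituted alkene over the acrylate and attack from the equatorial direction of the all-equatorial chair (away from the two syn-axial ring hydrogens), which places the tertiary OH equatorial and the CH2OH axial, that is (6S).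

Step 15
Reactants: 18 the butenolide acid from step 12; 20 the diol from step 14
Product: 22 tert-butyl (1S,2S,3R,6S)-2-[(1E)-3-tert-butoxy-2-{[(tert-butyldiphenylsilyl)oxy]methyl}-3-oxoprop-1-en-1-yl]-6-{[((2E)-2-{[(tert-butyldiphenylsilyl)oxy]methyl}-3-[(4S,5R)-3-oxo-5-(propan-2-yl)-1,3,4,5,6,7-hexahydro-2-benzofuran-4-yl]prop-2-enoyl)oxy]methyl}-6-hydroxy-3-(propan-2-yl)cyclohexane-1-carboxylate, via mixed anhydride 21 (not isolated)
Conditions: 18, 2,4,6-trichlorobenzoyl chloride, Et3N, THF, rt; then 20, DMAP, toluene, rt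
Reagents that add atoms: none
Why: Yamaguchi esterification, in which the primary hydroxyl should attack the less hindered acyl carbon of the mixed anhydride under DMAP catalysis while the tertiary hydroxyl stays free and the tert-butyl ester resists lactonisation by the neighbouring CH2OH.

Step 16
Reactants: 22 the bis-silylated ester from step 15
Product: 23 tert-butyl (1S,2S,3R,6S)-2-[(1E)-3-tert-butoxy-2-(hydroxymethyl)-3-oxoprop-1-en-1-yl]-6-hydroxy-6-{[((2E)-2-(hydroxymethyl)-3-[(4S,5R)-3-oxo-5-(propan-2-yl)-1,3,4,5,6,7-hexahydro-2-benzofuran-4-yl]prop-2-enoyl)oxy]methyl}-3-(propan-2-yl)cyclohexane-1-carboxylate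
Conditions: HF·pyridine, pyridine/THF, 0 °C to rt
Reagents that add atoms: none
Why: fluoride-driven Si–O cleavage should remove both primary silyl ethers while the tert-butyl esters, the butenolide and the linking ester are stable to buffered HF.

Step 17
Reactants: 23 the di-tert-butyl ester triol from step 16
Product: 24 (1S,2S,3R,6S)-2-[(1E)-2-carboxy-3-hydroxyprop-1-en-1-yl]-6-hydroxy-6-{[((2E)-2-(hydroxymethyl)-3-[(4S,5R)-3-oxo-5-(propan-2-yl)-1,3,4,5,6,7-hexahydro-2-benzofuran-4-yl]prop-2-enoyl)oxy]methyl}-3-(propan-2-yl)cyclohexane-1-carboxylic acid (CNP0071646.2)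
Conditions: TFA/CH2Cl2 1:3, 0 °C to rt; evaporation
Reagents that add atoms: none
Why: acidolysis of the two tert-butyl esters by loss of 2-methylpropene should leave the tertiary alcohol (deactivated by the adjacent acyloxymethyl and carboxyl groups) and both esters intact and gives only volatile by-products.

**Compound list**

1 | tert-butyl acrylate | C=CC(=O)OC(C)(C)C | starting material
2 | 2,2-dimethoxyacetaldehyde | COC(OC)C=O | starting material
3 | tert-butyl 3-hydroxy-4,4-dimethoxy-2-methylidenebutanoate (racemic) | C=C(C(O)C(OC)OC)C(=O)OC(C)(C)C | intermediate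
4 | tert-butyl 3-(acetyloxy)-4,4-dimethoxy-2-methylidenebutanoate (racemic, not isolated) | C=C(C(OC(C)=O)C(OC)OC)C(=O)OC(C)(C)C | intermediate
5 | tert-butyl (2E)-2-[(acetyloxy)methyl]-4,4-dimethoxybut-2-enoate | COC(OC)/C=C(\COC(C)=O)C(=O)OC(C)(C)C | intermediate
6 | tert-butyl (2E)-2-(hydroxymethyl)-4,4-dimethoxybut-2-enoate | COC(OC)/C=C(\CO)C(=O)OC(C)(C)C | intermediate
7 | tert-butyl (2E)-2-{[(tert-butyldiphenylsilyl)oxy]methyl}-4,4-dimethoxybut-2-enoate | COC(OC)/C=C(\CO[Si](c1ccccc1)(c1ccccc1)C(C)(C)C)C(=O)OC(C)(C)C | intermediate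
8 | tert-butyl (2E)-2-{[(tert-butyldiphenylsilyl)oxy]methyl}-4-oxobut-2-enoate | O=C/C=C(\CO[Si](c1ccccc1)(c1ccccc1)C(C)(C)C)C(=O)OC(C)(C)C | intermediate
9 | tert-butyl 3-oxobutanoate | CC(=O)CC(=O)OC(C)(C)C | starting material
10 | 1-bromo-3-methylbut-2-ene | CC(C)=CCBr | starting material
11 | tert-butyl 7-methyl-3-oxooct-6-enoate | CC(C)=CCCC(=O)CC(=O)OC(C)(C)C | intermediate
12 | di-tert-butyl (2E,4Z)-2-{[(tert-butyldiphenylsilyl)oxy]methyl}-5-(5-methylhex-4-enoyl)hexa-2,4-dienedioate | CC(C)=CCCC(=O)/C(C(=O)OC(C)(C)C)=C/C=C(\CO[Si](c1ccccc1)(c1ccccc1)C(C)(C)C)C(=O)OC(C)(C)C | intermediate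
13 | tert-butyl (1S,2R,3S)-2-[(1E)-3-tert-butoxy-2-{[(tert-butyldiphenylsilyl)oxy]methyl}-3-oxoprop-1-en-1-yl]-6-oxo-3-(prop-1-en-2-yl)cyclohexane-1-carboxylate | C=C(C)[C@H]1CCC(=O)[C@@H](C(=O)OC(C)(C)C)[C@@H]1/C=C(\CO[Si](c1ccccc1)(c1ccccc1)C(C)(C)C)C(=O)OC(C)(C)C | intermediate
14 | tert-butyl (1S,2S,3R)-2-[(1E)-3-tert-butoxy-2-{[(tert-butyldiphenylsilyl)oxy]methyl}-3-oxoprop-1-en-1-yl]-6-oxo-3-(propan-2-yl)cyclohexane-1-carboxylate | CC(C)[C@H]1CCC(=O)[C@@H](C(=O)OC(C)(C)C)[C@@H]1/C=C(\CO[Si](c1ccccc1)(c1ccccc1)C(C)(C)C)C(=O)OC(C)(C)C | intermediate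
15 | tert-butyl (5R,6S)-6-[(1E)-3-tert-butoxy-2-{[(tert-butyldiphenylsilyl)oxy]methyl}-3-oxoprop-1-en-1-yl]-5-(propan-2-yl)-2-{[(trifluoromethyl)sulfonyl]oxy}cyclohex-1-ene-1-carboxylate | CC(C)[C@H]1CCC(OS(=O)(=O)C(F)(F)F)=C(C(=O)OC(C)(C)C)[C@@H]1/C=C(\CO[Si](c1ccccc1)(c1ccccc1)C(C)(C)C)C(=O)OC(C)(C)C | intermediate
16 | tert-butyl (5R,6S)-6-[(1E)-3-tert-butoxy-2-{[(tert-butyldiphenylsilyl)oxy]methyl}-3-oxoprop-1-en-1-yl]-2-(hydroxymethyl)-5-(propan-2-yl)cyclohex-1-ene-1-carboxylate | CC(C)[C@H]1CCC(CO)=C(C(=O)OC(C)(C)C)[C@@H]1/C=C(\CO[Si](c1ccccc1)(c1ccccc1)C(C)(C)C)C(=O)OC(C)(C)C | intermediate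
17 | (5R,6S)-6-[(1E)-2-carboxy-3-{[tert-butyldiphenylsilyl]oxy}prop-1-en-1-yl]-2-(hydroxymethyl)-5-(propan-2-yl)cyclohex-1-ene-1-carboxylic acid (not isolated) | CC(C)[C@H]1CCC(CO)=C(C(=O)O)[C@@H]1/C=C(\CO[Si](c1ccccc1)(c1ccccc1)C(C)(C)C)C(=O)O | intermediate
18 | (2E)-2-{[(tert-butyldiphenylsilyl)oxy]methyl}-3-[(4S,5R)-3-oxo-5-(propan-2-yl)-1,3,4,5,6,7-hexahydro-2-benzofuran-4-yl]prop-2-enoic acid | OC(=O)/C(=C/[C@H]1C2=C(CC[C@@H]1C(C)C)COC2=O)CO[Si](c1ccccc1)(c1ccccc1)C(C)(C)C | intermediate
19 | tert-butyl (1S,2S,3R)-2-[(1E)-3-tert-butoxy-2-{[(tert-butyldiphenylsilyl)oxy]methyl}-3-oxoprop-1-en-1-yl]-6-methylidene-3-(propan-2-yl)cyclohexane-1-carboxylate | CC(C)[C@H]1CCC(=C)[C@@H](C(=O)OC(C)(C)C)[C@@H]1/C=C(\CO[Si](c1ccccc1)(c1ccccc1)C(C)(C)C)C(=O)OC(C)(C)C | intermediate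
20 | tert-butyl (1S,2S,3R,6S)-2-[(1E)-3-tert-butoxy-2-{[(tert-butyldiphenylsilyl)oxy]methyl}-3-oxoprop-1-en-1-yl]-6-hydroxy-6-(hydroxymethyl)-3-(propan-2-yl)cyclohexane-1-carboxylate | CC(C)[C@H]1CC[C@@](O)(CO)[C@@H](C(=O)OC(C)(C)C)[C@@H]1/C=C(\CO[Si](c1ccccc1)(c1ccccc1)C(C)(C)C)C(=O)OC(C)(C)C | intermediate
21 | (2E)-2-{[(tert-butyldiphenylsilyl)oxy]methyl}-3-[(4S,5R)-3-oxo-5-(propan-2-yl)-1,3,4,5,6,7-hexahydro-2-benzofuran-4-yl]prop-2-enoic 2,4,6-trichlorobenzoic anhydride (not isolated) | O=C(OC(=O)c1c(Cl)cc(Cl)cc1Cl)/C(=C/[C@H]1C2=C(CC[C@@H]1C(C)C)COC2=O)CO[Si](c1ccccc1)(c1ccccc1)C(C)(C)C | intermediate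
22 | tert-butyl (1S,2S,3R,6S)-2-[(1E)-3-tert-butoxy-2-{[(tert-butyldiphenylsilyl)oxy]methyl}-3-oxoprop-1-en-1-yl]-6-{[((2E)-2-{[(tert-butyldiphenylsilyl)oxy]methyl}-3-[(4S,5R)-3-oxo-5-(propan-2-yl)-1,3,4,5,6,7-hexahydro-2-benzofuran-4-yl]prop-2-enoyl)oxy]methyl}-6-hydroxy-3-(propan-2-yl)cyclohexane-1-carboxylate | CC(C)[C@H]1CC[C@@](O)(COC(=O)/C(=C/[C@H]2C3=C(CC[C@@H]2C(C)C)COC3=O)CO[Si](c4ccccc4)(c4ccccc4)C(C)(C)C)[C@@H](C(=O)OC(C)(C)C)[C@@H]1/C=C(\CO[Si](c1ccccc1)(c1ccccc1)C(C)(C)C)C(=O)OC(C)(C)C | intermediate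
23 | tert-butyl (1S,2S,3R,6S)-2-[(1E)-3-tert-butoxy-2-(hydroxymethyl)-3-oxoprop-1-en-1-yl]-6-hydroxy-6-{[((2E)-2-(hydroxymethyl)-3-[(4S,5R)-3-oxo-5-(propan-2-yl)-1,3,4,5,6,7-hexahydro-2-benzofuran-4-yl]prop-2-enoyl)oxy]methyl}-3-(propan-2-yl)cyclohexane-1-carboxylate | CC(C)[C@H]1CC[C@@](O)(COC(=O)/C(=C/[C@H]2C3=C(CC[C@@H]2C(C)C)COC3=O)CO)[C@@H](C(=O)OC(C)(C)C)[C@@H]1/C=C(\CO)C(=O)OC(C)(C)C | intermediate
24 | (1S,2S,3R,6S)-2-[(1E)-2-carboxy-3-hydroxyprop-1-en-1-yl]-6-hydroxy-6-{[((2E)-2-(hydroxymethyl)-3-[(4S,5R)-3-oxo-5-(propan-2-yl)-1,3,4,5,6,7-hexahydro-2-benzofuran-4-yl]prop-2-enoyl)oxy]methyl}-3-(propan-2-yl)cyclohexane-1-carboxylic acid (CNP0071646.2) | CC(C)[C@H]1CC[C@@](O)(COC(=O)/C(=C/[C@H]2C3=C(CC[C@@H]2C(C)C)COC3=O)CO)[C@@H](C(=O)O)[C@@H]1/C=C(\CO)C(=O)O | target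

**Step count and risks**

Total step count: 17. Longest linear sequence: 14 steps (steps 1–5, 7–12 and 15–17).

Steps most likely to fail:

1. Step 8 (Proposed new method). The catalyst may give poor facial discrimination, turnover may stall because the product β-keto ester stays bound to copper, or the minor alkylidene isomer may close to the cis diastereomer. The fallback sets out from 12: a catalytic amount of ZnBr2 in CH2Cl2 at −20 °C (the known Lewis-acid-promoted intramolecular ene reaction of alkylidene 1,3-dicarbonyl compounds) should give the racemic cyclised keto ester F1. Condensation of the racemic cyclised keto ester F1 with (1S)-1-phenylethanamine (AcOH cat., MgSO4, toluene) should give two diastereomeric hydrogen-bonded enamino esters, from which the (5S,6R) enamino ester F2 is separated by chromatography or crystallisation. Hydrolysis of the (5S,6R) enamino ester F2 with aqueous acetic acid in THF returns to the route at 13.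

2. Step 13. The β-keto ester may enolise to an unreactive titanium or zinc enolate, or the new double bond may migrate into conjugation with the ester. The fallback sets out from 14: addition of the weakly basic organocerium reagent made from Me3SiCH2Li and CeCl3 (THF, −78 °C) to the ketone should give the β-hydroxysilane F3. Acid-induced Peterson elimination of the β-hydroxysilane F3 (cat. p-toluenesulfonic acid, CH2Cl2, 0 °C) returns to the route at 19.

3. Step 15. Acylation of the neopentyl-type primary hydroxyl next to the quaternary carbinol may be slow, so that base-induced lactonisation of 20 or decay of the mixed anhydride wins. The fallback sets out from 20: selective sulfonylation of the primary hydroxyl (TsCl, pyridine, 0 °C) should give the primary tosylate F4, which should close with DBU to the spiro-epoxide F5 with retention at the carbinol carbon. Opening of the spiro-epoxide F5 at its CH2 terminus by the cesium carboxylate of 18 (Cs2CO3, DMF, 60 °C) forms the same ester bond from the alkyl side and frees the tertiary hydroxyl, returning to the route at 22.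

Further compounds
F1 | step 8 | rac-tert-butyl (1S,2R,3S)-2-[(1E)-3-tert-butoxy-2-{[(tert-butyldiphenylsilyl)oxy]methyl}-3-oxoprop-1-en-1-yl]-6-oxo-3-(prop-1-en-2-yl)cyclohexane-1-carboxylate (racemate of 13, both enantiomers given) | C=C(C)[C@H]1CCC(=O)[C@@H](C(=O)OC(C)(C)C)[C@@H]1/C=C(\CO[Si](c1ccccc1)(c1ccccc1)C(C)(C)C)C(=O)OC(C)(C)C.C=C(C)[C@@H]1CCC(=O)[C@H](C(=O)OC(C)(C)C)[C@H]1/C=C(\CO[Si](c1ccccc1)(c1ccccc1)C(C)(C)C)C(=O)OC(C)(C)C
F2 | step 8 | tert-butyl (5S,6R)-6-[(1E)-3-tert-butoxy-2-{[(tert-butyldiphenylsilyl)oxy]methyl}-3-oxoprop-1-en-1-yl]-2-{[(1S)-1-phenylethyl]amino}-5-(prop-1-en-2-yl)cyclohex-1-ene-1-carboxylate | C=C(C)[C@H]1CCC(N[C@@H](C)c2ccccc2)=C(C(=O)OC(C)(C)C)[C@@H]1/C=C(\CO[Si](c1ccccc1)(c1ccccc1)C(C)(C)C)C(=O)OC(C)(C)C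
F3 | step 13 | tert-butyl (1S,2S,3R)-2-[(1E)-3-tert-butoxy-2-{[(tert-butyldiphenylsilyl)oxy]methyl}-3-oxoprop-1-en-1-yl]-6-hydroxy-3-(propan-2-yl)-6-[(trimethylsilyl)methyl]cyclohexane-1-carboxylate (either configuration at C-6) | CC(C)[C@H]1CCC(O)(C[Si](C)(C)C)[C@@H](C(=O)OC(C)(C)C)[C@@H]1/C=C(\CO[Si](c1ccccc1)(c1ccccc1)C(C)(C)C)C(=O)OC(C)(C)C
F4 | step 15 | tert-butyl (1S,2S,3R,6S)-2-[(1E)-3-tert-butoxy-2-{[(tert-butyldiphenylsilyl)oxy]methyl}-3-oxoprop-1-en-1-yl]-6-hydroxy-6-({[(4-methylphenyl)sulfonyl]oxy}methyl)-3-(propan-2-yl)cyclohexane-1-carboxylate | CC(C)[C@H]1CC[C@@](O)(COS(=O)(=O)c2ccc(C)cc2)[C@@H](C(=O)OC(C)(C)C)[C@@H]1/C=C(\CO[Si](c1ccccc1)(c1ccccc1)C(C)(C)C)C(=O)OC(C)(C)C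
F5 | step 15 | tert-butyl (3S,4S,5S,6R)-5-[(1E)-3-tert-butoxy-2-{[(tert-butyldiphenylsilyl)oxy]methyl}-3-oxoprop-1-en-1-yl]-6-(propan-2-yl)-1-oxaspiro[2.5]octane-4-carboxylate | CC(C)[C@H]1CC[C@@]2(CO2)[C@@H](C(=O)OC(C)(C)C)[C@@H]1/C=C(\CO[Si](c1ccccc1)(c1ccccc1)C(C)(C)C)C(=O)OC(C)(C)C
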